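**Retrosynthetic overview**
1. Target ⇐ C8 isobutyrate by Mitsunobu inversion, then acid unmasking of the C3/C10 hemiketal; the THF ring forms last and spontaneously.
2. Ten-membered ring ⇐ intramolecular carbonylative B-alkyl Suzuki coupling (C2–C3–C4, C3 from CO) between a (Z)-vinyl iodide and a C1=C2 vinyl group.
3. Key step: [2,3]-Wittig rearrangement of a propargyl allyl ether carboxylate makes C6–C7, sets C6/C7 and the exocyclic methylene; the γ-lactone closes on work-up.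
4. Wittig substrate ⇐ Baylis–Hillman/SN2′ bromide of a dioxane aldehyde plus but-2-yne-1,4-diol; C10 from a chelation-controlled vinyl Grignard addition.
5. All chirality comes from (S)-benzyl glycidyl ether (C8). Ring order: dioxane (temporary) → γ-lactone → ten-membered carbocycle → THF hemiketal.

Assumption: atom labels C1–C15 follow germacrane numbering (C12 lactone carbonyl, C13 exocyclic methylene, C14 methyl on C10, C15 the CH2O carbon on C4); all numbered starting materials are bought.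

**Route**

Step 1
Reactants: 1 (S)-benzyl glycidyl ether [(2S)-2-[(benzyloxy)methyl]oxirane]; 2 isopropenylmagnesium bromide
Product: 3 (2S)-1-(benzyloxy)-4-methylpent-4-en-2-ol
Conditions: CuI (10 mol %), THF, −40 → 0 °C
Reagents that add atoms: none
Why: Copper-catalysed Grignard opening of the terminal epoxide at its CH2 carbon (SN2) leaves the bought C8 stereocentre untouched.

Step 2
Reactants: 3 (2S)-1-(benzyloxy)-4-methylpent-4-en-2-ol
Product: 4 (4S)-5-(benzyloxy)-4-hydroxypentan-2-one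
Conditions: O3, CH2Cl2/MeOH, −78 °C; then Me2S, −78 → 23 °C
Reagents that add atoms: ozone, [O-][O+]=O
Why: Ozonolysis with reductive work-up cleaves the 1,1-disubstituted alkene to the methyl ketone without affecting the carbinol centre.

Step 3
Reactants: 4 (4S)-5-(benzyloxy)-4-hydroxypentan-2-one; 5 vinylmagnesium bromide
Product: 6 (2S,4S)-1-(benzyloxy)-4-methylhex-5-ene-2,4-diol
Conditions: CH2=CHMgBr (3 equiv), THF, −78 °C
Reagents that add atoms: none
Why: Chelation-controlled Grignard addition, in which the magnesium alkoxide at C8 chelates the ketone and vinyl adds axially to the six-membered chelate, gives the 1,3-anti diol and so sets C10 from C8.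

Step 4
Reactants: 6 (2S,4S)-1-(benzyloxy)-4-methylhex-5-ene-2,4-diol
Product: 7 (4S,6S)-6-[(benzyloxy)methyl]-4-ethenyl-2,2,4-trimethyl-1,3-dioxane
Conditions: Me2C(OMe)2, PPTS (cat.), CH2Cl2, 23 °C
Reagents that add atoms: 2,2-dimethoxypropane, COC(C)(C)OC
Why: Acid-catalysed transketalisation protects the 1,3-diol as an acetonide and fixes the C8–O bond as the control element for step 10.

Step 5
Reactants: 7 (4S,6S)-6-[(benzyloxy)methyl]-4-ethenyl-2,2,4-trimethyl-1,3-dioxane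
Product: 8 [(4S,6S)-6-ethenyl-2,2,6-trimethyl-1,3-dioxan-4-yl]methanol
Conditions: lithium 4,4'-di-tert-butylbiphenylide, THF, −78 °C
Reagents that add atoms: none
Why: Single-electron reductive cleavage of the benzyl ether by the arene radical anion spares the isolated vinyl group and the acetonide.

Step 6
Reactants: 8 [(4S,6S)-6-ethenyl-2,2,6-trimethyl-1,3-dioxan-4-yl]methanol
Product: 9 (4S,6S)-6-ethenyl-2,2,6-trimethyl-1,3-dioxane-4-carbaldehyde
Conditions: Dess–Martin periodinane, CH2Cl2, 0 → 23 °C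
Reagents that add atoms: none
Why: Dess–Martin oxidation gives the α-alkoxy aldehyde under non-basic conditions that do not epimerise C8.

Step 7
Reactants: 9 (4S,6S)-6-ethenyl-2,2,6-trimethyl-1,3-dioxane-4-carbaldehyde; 10 methyl acrylate
Product: 11 methyl 2-{[(4S,6S)-6-ethenyl-2,2,6-trimethyl-1,3-dioxan-4-yl](hydroxy)methyl}prop-2-enoate (both carbinol epimers)
Conditions: DABCO (1 equiv), methyl acrylate (5 equiv), 1,4-dioxane/H2O, 23 °C, 3 d
Reagents that add atoms: none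
Why: Morita–Baylis–Hillman reaction of the activated α-alkoxy aldehyde; the new carbinol centre is left uncontrolled because step 8 erases it.

Step 8
Reactants: 11 methyl 2-{[(4S,6S)-6-ethenyl-2,2,6-trimethyl-1,3-dioxan-4-yl](hydroxy)methyl}prop-2-enoate
Product: 12 methyl (2Z)-2-(bromomethyl)-3-[(4S,6S)-6-ethenyl-2,2,6-trimethyl-1,3-dioxan-4-yl]prop-2-enoate
Conditions: NBS, Me2S, CH2Cl2, 0 → 23 °C
Reagents that add atoms: N-bromosuccinimide, O=C1CCC(=O)N1Br
Why: Corey–Kim-type activation followed by SN2′ attack of bromide gives the conjugated allyl bromide with the thermodynamic geometry (ester trans, CH2Br cis to the dioxane).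

Step 9
Reactants: 12 methyl (2Z)-2-(bromomethyl)-3-[(4S,6S)-6-ethenyl-2,2,6-trimethyl-1,3-dioxan-4-yl]prop-2-enoate; 13 but-2-yne-1,4-diol
Product: 15 (2E)-3-[(4S,6S)-6-ethenyl-2,2,6-trimethyl-1,3-dioxan-4-yl]-2-{[(4-hydroxybut-2-yn-1-yl)oxy]methyl}prop-2-enoic acid, via ether ester 14 (not isolated)
Conditions: NaH (1.1 equiv), diol 13 (5 equiv), THF, 0 °C; then LiOH, H2O, 23 °C; aq. HCl to pH 3
Reagents that add atoms: lithium hydroxide, [Li+].[OH-]
Why: Williamson ether synthesis (SN2 at the primary allylic bromide, alkene geometry kept) followed by saponification gives the carboxylate that tolerates the strong base of step 10.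

Step 10
Reactants: 15 (2E)-3-[(4S,6S)-6-ethenyl-2,2,6-trimethyl-1,3-dioxan-4-yl]-2-{[(4-hydroxybut-2-yn-1-yl)oxy]methyl}prop-2-enoic acid
Product: 17 (4R,5R)-4-[(4S,6S)-6-ethenyl-2,2,6-trimethyl-1,3-dioxan-4-yl]-5-(3-hydroxyprop-1-yn-1-yl)-3-methylideneoxolan-2-one, via hydroxy acid 16 (not isolated)
Conditions: LiN(iPr)2 (3.5 equiv), THF, −78 → −30 °C; aq. HCl (pH 3); PPTS (cat.), CH2Cl2, 23 °C
Reagents that add atoms: none
Why: Deprotonation at propargylic C6 (the neighbouring alkoxide shields C15) triggers the [2,3]-Wittig sigmatropic rearrangement, which forms C6–C7 and the C11=C13 methylene; the (Z)-allyl ether gives the syn C6/C7 pair and the carbanion adds anti to the dioxane C8–O bond (Felkin–Anh-type, conformation fixed by allylic strain), so both centres follow from C8 and the hydroxy acid lactonises to the cis-lactone.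

Step 11
Reactants: 17 (4R,5R)-4-[(4S,6S)-6-ethenyl-2,2,6-trimethyl-1,3-dioxan-4-yl]-5-(3-hydroxyprop-1-yn-1-yl)-3-methylideneoxolan-2-one
Product: 19 (4R,5R)-4-[(4S,6S)-6-ethenyl-2,2,6-trimethyl-1,3-dioxan-4-yl]-5-[(1Z)-3-hydroxy-2-iodoprop-1-en-1-yl]-3-methylideneoxolan-2-one, via vinylstannane 18 (not isolated)
Conditions: Bu3SnH, [(C5Me5)RuCl]4 (2.5 mol %), CH2Cl2, 23 °C; then I2, 0 °C
Reagents that add atoms: iodine, II
Why: Hydroxyl-directed ruthenium-catalysed trans-hydrostannation puts tin on C4 (next to the CH2OH) and hydrogen on C5 in an anti fashion, and iododestannylation with retention gives the vinyl iodide whose C4 substituent is cis to C6.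

Step 12
Reactants: 19 (4R,5R)-4-[(4S,6S)-6-ethenyl-2,2,6-trimethyl-1,3-dioxan-4-yl]-5-[(1Z)-3-hydroxy-2-iodoprop-1-en-1-yl]-3-methylideneoxolan-2-one
Product: 20 (4R,5R)-5-[(1Z)-3-{[tert-butyl(diphenyl)silyl]oxy}-2-iodoprop-1-en-1-yl]-4-[(4S,6S)-6-ethenyl-2,2,6-trimethyl-1,3-dioxan-4-yl]-3-methylideneoxolan-2-one
Conditions: tBuPh2SiCl, imidazole, CH2Cl2, 0 °C
Reagents that add atoms: tert-butyl(chloro)diphenylsilane, CC(C)(C)[Si](Cl)(c1ccccc1)c1ccccc1
Why: Silylation of the only free (primary) alcohol gives an ether that survives steps 13–15 and keeps C15–OH out of the Mitsunobu reaction.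

Step 13
Reactants: 20 (4R,5R)-5-[(1Z)-3-{[tert-butyl(diphenyl)silyl]oxy}-2-iodoprop-1-en-1-yl]-4-[(4S,6S)-6-ethenyl-2,2,6-trimethyl-1,3-dioxan-4-yl]-3-methylideneoxolan-2-one
Product: 22 (4Z,6S,7R,8S,10R)-15-{[tert-butyl(diphenyl)silyl]oxy}-8,10-(isopropylidenedioxy)-3-oxogermacra-4,11(13)-dien-12,6-olide, via alkylborane 21 (not isolated)
Conditions: 9-BBN-H, THF, 23 °C; then Pd(PPh3)4 (10 mol %), K3PO4, CO (1 atm), THF/benzene, 23 °C, syringe pump (2 mM)
Reagents that add atoms: carbon monoxide, [C-]#[O+]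
Why: Anti-Markovnikov hydroboration of the terminal vinyl group and intramolecular carbonylative Suzuki–Miyaura coupling close the ten-membered ring; oxidative addition and CO insertion keep the alkene geometry, so C3 ends up cis to C6.

Step 14
Reactants: 22 (4Z,6S,7R,8S,10R)-15-{[tert-butyl(diphenyl)silyl]oxy}-8,10-(isopropylidenedioxy)-3-oxogermacra-4,11(13)-dien-12,6-olide
Product: 23 (3S,4Z,6S,7R,8S,10R)-15-{[tert-butyl(diphenyl)silyl]oxy}-3,10-epoxy-8-hydroxy-3-methoxygermacra-4,11(13)-dien-12,6-olide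
Conditions: PPTS (cat.), MeOH, 23 °C
Reagents that add atoms: methanol, CO
Why: Acid-catalysed transketalisation removes the acetonide, and the freed C10–OH closes onto the C3 ketone as a cyclic methyl ketal whose C3 configuration is dictated by the bridged ring, leaving C8–OH as the only free hydroxyl.

Step 15
Reactants: 23 (3S,4Z,6S,7R,8S,10R)-15-{[tert-butyl(diphenyl)silyl]oxy}-3,10-epoxy-8-hydroxy-3-methoxygermacra-4,11(13)-dien-12,6-olide; 24 isobutyric acid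
Product: 25 (3S,4Z,6S,7R,8R,10R)-15-{[tert-butyl(diphenyl)silyl]oxy}-3,10-epoxy-3-methoxy-8-(2-methylpropanoyloxy)germacra-4,11(13)-dien-12,6-olide
Conditions: PPh3, DIAD, toluene, 0 → 23 °C
Reagents that add atoms: none
Why: Mitsunobu esterification (SN2 with inversion) installs the isobutyrate and turns the 8S alcohol into the required 8R ester.

Step 16
Reactants: 25 (3S,4Z,6S,7R,8R,10R)-15-{[tert-butyl(diphenyl)silyl]oxy}-3,10-epoxy-3-methoxy-8-(2-methylpropanoyloxy)germacra-4,11(13)-dien-12,6-olide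
Product: 26 (3S,4Z,6S,7R,8R,10R)-3,10-epoxy-3,15-dihydroxy-8-(2-methylpropanoyloxy)germacra-4,11(13)-dien-12,6-olide (CNP0282937.2)
Conditions: aq. HF (48 %), MeCN, 0 → 23 °C
Reagents that add atoms: water, O
Why: Fluoride-mediated desilylation and acid hydrolysis of the methyl ketal free both hydroxyls, and the hemiketal stays in the only possible cis-bridged form, which fixes C3.

**Compound list**
1 | (S)-benzyl glycidyl ether, (2S)-2-[(benzyloxy)methyl]oxirane | O1C[C@H]1COCc2ccccc2 | starting material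
2 | isopropenylmagnesium bromide | C=C(C)[Mg]Br | starting material
3 | (2S)-1-(benzyloxy)-4-methylpent-4-en-2-ol | C=C(C)C[C@H](O)COCc1ccccc1 | intermediate
4 | (4S)-5-(benzyloxy)-4-hydroxypentan-2-one | CC(=O)C[C@H](O)COCc1ccccc1 | intermediate
5 | vinylmagnesium bromide | C=C[Mg]Br | starting material
6 | (2S,4S)-1-(benzyloxy)-4-methylhex-5-ene-2,4-diol | C=C[C@@](C)(O)C[C@H](O)COCc1ccccc1 | intermediate
7 | (4S,6S)-6-[(benzyloxy)methyl]-4-ethenyl-2,2,4-trimethyl-1,3-dioxane | C=C[C@]1(C)C[C@@H](COCc2ccccc2)OC(C)(C)O1 | intermediate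
8 | [(4S,6S)-6-ethenyl-2,2,6-trimethyl-1,3-dioxan-4-yl]methanol | C=C[C@]1(C)C[C@@H](CO)OC(C)(C)O1 | intermediate
9 | (4S,6S)-6-ethenyl-2,2,6-trimethyl-1,3-dioxane-4-carbaldehyde | C=C[C@]1(C)C[C@@H](C=O)OC(C)(C)O1 | intermediate
10 | methyl acrylate | C=CC(=O)OC | starting material
11 | methyl 2-{[(4S,6S)-6-ethenyl-2,2,6-trimethyl-1,3-dioxan-4-yl](hydroxy)methyl}prop-2-enoate (carbinol epimers) | C=C[C@]1(C)C[C@@H](C(O)C(=C)C(=O)OC)OC(C)(C)O1 | intermediate
12 | methyl (2Z)-2-(bromomethyl)-3-[(4S,6S)-6-ethenyl-2,2,6-trimethyl-1,3-dioxan-4-yl]prop-2-enoate | C=C[C@]1(C)C[C@@H](/C=C(\CBr)C(=O)OC)OC(C)(C)O1 | intermediate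
13 | but-2-yne-1,4-diol | OCC#CCO | starting material
14 | methyl (2E)-3-[(4S,6S)-6-ethenyl-2,2,6-trimethyl-1,3-dioxan-4-yl]-2-{[(4-hydroxybut-2-yn-1-yl)oxy]methyl}prop-2-enoate (ether ester) | C=C[C@]1(C)C[C@@H](/C=C(\COCC#CCO)C(=O)OC)OC(C)(C)O1 | intermediate
15 | (2E)-3-[(4S,6S)-6-ethenyl-2,2,6-trimethyl-1,3-dioxan-4-yl]-2-{[(4-hydroxybut-2-yn-1-yl)oxy]methyl}prop-2-enoic acid | C=C[C@]1(C)C[C@@H](/C=C(\COCC#CCO)C(=O)O)OC(C)(C)O1 | intermediate
16 | (3S,4R)-3-[(4S,6S)-6-ethenyl-2,2,6-trimethyl-1,3-dioxan-4-yl]-4,7-dihydroxy-2-methylidenehept-5-ynoic acid (hydroxy acid) | C=C[C@]1(C)C[C@@H]([C@H]([C@@H](O)C#CCO)C(=C)C(=O)O)OC(C)(C)O1 | intermediate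
17 | (4R,5R)-4-[(4S,6S)-6-ethenyl-2,2,6-trimethyl-1,3-dioxan-4-yl]-5-(3-hydroxyprop-1-yn-1-yl)-3-methylideneoxolan-2-one | C=C1C(=O)O[C@@H](C#CCO)[C@H]1[C@@H]2C[C@@](C)(C=C)OC(C)(C)O2 | intermediate
18 | (4R,5R)-4-[(4S,6S)-6-ethenyl-2,2,6-trimethyl-1,3-dioxan-4-yl]-5-[(1Z)-3-hydroxy-2-(tributylstannyl)prop-1-en-1-yl]-3-methylideneoxolan-2-one (vinylstannane) | C=C1C(=O)O[C@@H](/C=C(\[Sn](CCCC)(CCCC)CCCC)CO)[C@H]1[C@@H]2C[C@@](C)(C=C)OC(C)(C)O2 | intermediate
19 | (4R,5R)-4-[(4S,6S)-6-ethenyl-2,2,6-trimethyl-1,3-dioxan-4-yl]-5-[(1Z)-3-hydroxy-2-iodoprop-1-en-1-yl]-3-methylideneoxolan-2-one | C=C1C(=O)O[C@@H](/C=C(\I)CO)[C@H]1[C@@H]2C[C@@](C)(C=C)OC(C)(C)O2 | intermediate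
20 | (4R,5R)-5-[(1Z)-3-{[tert-butyl(diphenyl)silyl]oxy}-2-iodoprop-1-en-1-yl]-4-[(4S,6S)-6-ethenyl-2,2,6-trimethyl-1,3-dioxan-4-yl]-3-methylideneoxolan-2-one | C=C1C(=O)O[C@@H](/C=C(\I)CO[Si](c3ccccc3)(c3ccccc3)C(C)(C)C)[C@H]1[C@@H]2C[C@@](C)(C=C)OC(C)(C)O2 | intermediate
21 | (4R,5R)-4-[(4S,6R)-6-[2-(9-borabicyclo[3.3.1]nonan-9-yl)ethyl]-2,2,6-trimethyl-1,3-dioxan-4-yl]-5-[(1Z)-3-{[tert-butyl(diphenyl)silyl]oxy}-2-iodoprop-1-en-1-yl]-3-methylideneoxolan-2-one (alkylborane) | C=C1C(=O)O[C@@H](/C=C(\I)CO[Si](c3ccccc3)(c3ccccc3)C(C)(C)C)[C@H]1[C@@H]2C[C@@](C)(CCB3C4CCCC3CCC4)OC(C)(C)O2 | intermediate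
22 | (4Z,6S,7R,8S,10R)-15-{[tert-butyl(diphenyl)silyl]oxy}-8,10-(isopropylidenedioxy)-3-oxogermacra-4,11(13)-dien-12,6-olide | C=C1C(=O)O[C@H]2/C=C(/CO[Si](c4ccccc4)(c4ccccc4)C(C)(C)C)C(=O)CC[C@]3(C)C[C@@H]([C@@H]12)OC(C)(C)O3 | intermediate
23 | (3S,4Z,6S,7R,8S,10R)-15-{[tert-butyl(diphenyl)silyl]oxy}-3,10-epoxy-8-hydroxy-3-methoxygermacra-4,11(13)-dien-12,6-olide | C=C1C(=O)O[C@H]2/C=C(/CO[Si](c4ccccc4)(c4ccccc4)C(C)(C)C)[C@]3(OC)CC[C@](C)(C[C@H](O)[C@@H]12)O3 | intermediate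
24 | isobutyric acid | CC(C)C(=O)O | starting material
25 | (3S,4Z,6S,7R,8R,10R)-15-{[tert-butyl(diphenyl)silyl]oxy}-3,10-epoxy-3-methoxy-8-(2-methylpropanoyloxy)germacra-4,11(13)-dien-12,6-olide | C=C1C(=O)O[C@H]2/C=C(/CO[Si](c4ccccc4)(c4ccccc4)C(C)(C)C)[C@]3(OC)CC[C@](C)(C[C@@H](OC(=O)C(C)C)[C@@H]12)O3 | intermediate
26 | (3S,4Z,6S,7R,8R,10R)-3,10-epoxy-3,15-dihydroxy-8-(2-methylpropanoyloxy)germacra-4,11(13)-dien-12,6-olide (CNP0282937.2) | C=C1C(=O)O[C@H]2/C=C(/CO)[C@]3(O)CC[C@](C)(C[C@@H](OC(=O)C(C)C)[C@@H]12)O3 | target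

**Step count:** 16 steps in total; the longest linear sequence is 16 steps (1 → 26).

**Steps most likely to fail, with fallbacks**

Step 10 ([2,3]-Wittig on the trianion). The risks are γ-deprotonation of the unsaturated carboxylate with loss of the propargyloxy group, and weak syn or facial control. The fallback sets out from 12 and comes back at 17. Etherify 12 with 4-[(tert-butyldimethylsilyl)oxy]but-2-yn-1-ol (NaH, THF) to the silyl ether ester F1. Reduce it with iBu2AlH to the allylic alcohol F2. Run the same rearrangement on its lithium alkoxide (n-BuLi, 2.2 equiv, THF, −78 °C) to the diol F3. Close the lactone by MnO2 oxidation to the silyl-protected lactone F4, and cleave the silyl ether (Bu4NF, AcOH) to reach 17.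

Step 13 (carbonylative macrocyclisation). The risks are oligomers, coupling without CO and slow transmetalation. The fallback sets out from 20 and comes back at 22. Hydroborate and oxidise (9-BBN-H, then NaBO3·4H2O) to the primary alcohol F5. Oxidise it with Dess–Martin periodinane to the aldehyde F6. Close the ring by CrCl2/NiCl2-mediated Nozaki–Hiyama–Kishi coupling (DMSO/THF, high dilution) to the macrocyclic allylic alcohol F7 (C3 epimers), and oxidise with Dess–Martin periodinane to 22.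

Step 15 (Mitsunobu inversion at the hindered C8). The risks are elimination or no reaction. The fallback sets out from 23 and comes back at 25. Oxidise 23 with Dess–Martin periodinane to the C8 ketone F8. Reduce it with NaBH4/CeCl3·7H2O (MeOH, −78 °C); hydride should arrive on the face opposite the lactone and the oxygen bridge, giving the 8R alcohol F9. Acylate with isobutyric anhydride and DMAP to 25.

Further compounds
F1 | step 10 | methyl (2E)-2-{[(4-{[tert-butyl(dimethyl)silyl]oxy}but-2-yn-1-yl)oxy]methyl}-3-[(4S,6S)-6-ethenyl-2,2,6-trimethyl-1,3-dioxan-4-yl]prop-2-enoate | C=C[C@]1(C)C[C@@H](/C=C(\COCC#CCO[Si](C)(C)C(C)(C)C)C(=O)OC)OC(C)(C)O1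
F2 | step 10 | (2Z)-2-{[(4-{[tert-butyl(dimethyl)silyl]oxy}but-2-yn-1-yl)oxy]methyl}-3-[(4S,6S)-6-ethenyl-2,2,6-trimethyl-1,3-dioxan-4-yl]prop-2-en-1-ol | C=C[C@]1(C)C[C@@H](/C=C(\COCC#CCO[Si](C)(C)C(C)(C)C)CO)OC(C)(C)O1
F3 | step 10 | (3S,4R)-7-{[tert-butyl(dimethyl)silyl]oxy}-3-[(4S,6S)-6-ethenyl-2,2,6-trimethyl-1,3-dioxan-4-yl]-2-methylidenehept-5-yne-1,4-diol | C=C[C@]1(C)C[C@@H]([C@H]([C@@H](O)C#CCO[Si](C)(C)C(C)(C)C)C(=C)CO)OC(C)(C)O1
F4 | step 10 | (4R,5R)-5-(3-{[tert-butyl(dimethyl)silyl]oxy}prop-1-yn-1-yl)-4-[(4S,6S)-6-ethenyl-2,2,6-trimethyl-1,3-dioxan-4-yl]-3-methylideneoxolan-2-one | C=C1C(=O)O[C@@H](C#CCO[Si](C)(C)C(C)(C)C)[C@H]1[C@@H]2C[C@@](C)(C=C)OC(C)(C)O2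
F5 | step 13 | primary alcohol from 20 (2-hydroxyethyl in place of ethenyl on the dioxane) | C=C1C(=O)O[C@@H](/C=C(\I)CO[Si](c3ccccc3)(c3ccccc3)C(C)(C)C)[C@H]1[C@@H]2C[C@@](C)(CCO)OC(C)(C)O2
F6 | step 13 | aldehyde from F5 (2-oxoethyl on the dioxane) | C=C1C(=O)O[C@@H](/C=C(\I)CO[Si](c3ccccc3)(c3ccccc3)C(C)(C)C)[C@H]1[C@@H]2C[C@@](C)(CC=O)OC(C)(C)O2
F7 | step 13 | (4Z,6S,7R,8S,10R)-15-{[tert-butyl(diphenyl)silyl]oxy}-3-hydroxy-8,10-(isopropylidenedioxy)germacra-4,11(13)-dien-12,6-olide (C3 epimers) | C=C1C(=O)O[C@H]2/C=C(/CO[Si](c4ccccc4)(c4ccccc4)C(C)(C)C)C(O)CC[C@]3(C)C[C@@H]([C@@H]12)OC(C)(C)O3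
F8 | step 15 | (3S,4Z,6S,7S,10R)-15-{[tert-butyl(diphenyl)silyl]oxy}-3,10-epoxy-3-methoxy-8-oxogermacra-4,11(13)-dien-12,6-olide | C=C1C(=O)O[C@H]2/C=C(/CO[Si](c4ccccc4)(c4ccccc4)C(C)(C)C)[C@]3(OC)CC[C@](C)(CC(=O)[C@@H]12)O3
F9 | step 15 | (3S,4Z,6S,7R,8R,10R)-15-{[tert-butyl(diphenyl)silyl]oxy}-3,10-epoxy-8-hydroxy-3-methoxygermacra-4,11(13)-dien-12,6-olide | C=C1C(=O)O[C@H]2/C=C(/CO[Si](c4ccccc4)(c4ccccc4)C(C)(C)C)[C@]3(OC)CC[C@](C)(C[C@@H](O)[C@@H]12)O3
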